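Don't read a late target-to-isomer ratio in these runs as a fixed split. Isomer rises at every reading, while target falls after its plateau, so the ratio follows a stock that is passing through.

| flask | substrate | partner | remark | time |
|---|---|---|---|---|
| delta | 20 mM | 0.60 equiv | run made earlier |  |
| alpha | 20 mM | 0.90 equiv | run made earlier |  |
| flask | 20 mM | 1.20 equiv |  | 25 min |

| run | time / min | target / % | isomer of the product / % | substrate / % |
|---|---|---|---|---|
| delta | 1.33 | 5.1 | 2.3 | 94.7 |
| delta | 3.00 | 5.7 | 3.8 | 88.1 |
| delta | 6.00 | 7.2 | 4.6 | 81.5 |
| delta | 15.0 | 2.6 | 9.4 | 69.9 |
| alpha | 4.00 | 8.4 | 5.1 | 79.1 |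
| alpha | 8.00 | 7.6 | 8.7 | 69.5 |
| alpha | 12.0 | 7.3 | 11.7 | 60.2 |
| alpha | 15.0 | 4.0 | 14.2 | 56.6 |

(standard deviation of a reading: 1 percentage point)

- ratio of target to isomer of the product at 20 s
- ratio of target to isomer of the product at 3.0 min
- ratio of target to isomer of the product at 25 min
- which of target and isomer of the product there is more of at 25 min

- the numbers in the tables scatter with a standard deviation of 1 percentage point
- candidate steps: target -> over-reaction product; partner -> decomposed reagent; substrate + partner <-> target; substrate + partner <-> isomer of the product

Follow one molecule of substrate. At the first fork it becomes target or isomer. The last readings give isomer's share of the substrate consumed, its selectivity: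

delta 0.312, alpha 0.327, mean 0.320

At the second fork, target leaves for over-reaction product. At 15.0 min the readings miss 18.1 % in delta and 25.2 % in alpha. Count that as over-reaction product, and divide the mean target of the readings, times the elapsed time, by what is missing. This gives the target lifetime, the mean time a molecule stays target:

lifetime = 4.15 min

The first alpha reading, with partner taken at its charge, gives a consumption constant:

0.00326 /mM/min

Ignoring decomposition, [partner] in the flask stays 4.00 mM above [substrate]. The integrated second-order law then gives:

[substrate] at 25 min = 6.04 mM
isomer = 22.3 %
target = target's share of inflow × lifetime = 2.79 %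
ratio = 0.125

The weak link is the inflow's date. Inflow is falling, and a molecule present now entered about one lifetime earlier, so take it at 20.9 min:

[substrate] = 6.96 mM
target = 3.51 %
ratio = 0.157

I commit to 0.157, with isomer ahead. The forecast gives 2.6, 1.7 and 0.11, with isomer of the product ahead, on the ground that “target sits near quasi-steady 2–3% against about 25% isomer”, so my late ratio is higher.

The flask gives 2.58, 1.76 and 0.195, with isomer of the product ahead.

    target → over-reaction product (k = 0.00350 /s)
    partner → decomposed reagent (k = 2.70 × 10⁻⁴ /s)
    substrate + partner ⇌ target (K = 38.0 /M, k = 0.0540 /M/s)
    substrate + partner ⇌ isomer of the product (K = 92.0 /M, k = 0.0200 /M/s)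

At 25.0 min the flask holds 3.49 % target against 18.0 % isomer, and target is made at 0.728 of the rate it is used up, each step taken net. The neighbouring flask, charged with 8.0 mM substrate at the same equivalents, starts with 1.60 mM excess partner. The same lagged reckoning, with the same lifetime, gives it a ratio of 0.237, and that flask stands at 0.263.

The numbers in the tables are calculated for an exercise; noise was put on by code.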